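The readings were generated by integration with made-up constants; scatter was added.

**Target clock.** Target is what you asked about, with the hunch that maple's percentages carry over to both new flasks. We doubt it. At 80.0 min maple shows 31 % and birch 16 %, twice the percentage, yet [target] rose at 0.108 mM min⁻¹ in maple and 0.0880 mM min⁻¹ in birch, a factor of just 1.23. So the round looks roughly zero-order in starting material, and with a scatter of 1.5 percentage points on each reading we read nothing into the gap between those two figures.

the same everywhere: free catalyst 100 µM
- maple: starting material 28 mM; partner 40 mM; protic impurity 10 mM; run made earlier
- birch: starting material 44 mM; partner 40 mM; protic impurity 10 mM; run made earlier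
- Sunday's: starting material 20 mM; partner 40.0 mM; protic impurity 10.0 mM; time 0.50 h
- Tuesday's: starting material 20 mM; partner 40.0 mM; protic impurity 10.0 mM; time 2.0 h

| run | time / min | target / % | starting material / % |
|---|---|---|---|
| maple | 20.0 | 9 | 93 |
| maple | 40.0 | 15 | 83 |
| maple | 50.0 | 20 | 84 |
| maple | 80.0 | 31 | 69 |
| birch | 20.0 | 5 | 94 |
| birch | 40.0 | 9 | 92 |
| birch | 50.0 | 12 | 87 |
| birch | 80.0 | 16 | 80 |

(each reading ± 1.5 percentage points)

1. which of the two ends with the higher amount of target, in percent of the starting material charged ("neither" if they lie within 2 percentage points) (Sunday's / Tuesday's / neither)
2. target at the end, in percent of the starting material charged, Sunday's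
3. target at the end, in percent of the starting material charged, Tuesday's

- steps thought possible: partner + free catalyst -> catalyst intermediate A; starting material + catalyst intermediate A <-> catalyst intermediate B; catalyst intermediate B <-> by-product + catalyst intermediate C; catalyst intermediate C -> free catalyst + target; partner + protic impurity -> quenched reagent; starting material -> decomposition product; partner + catalyst intermediate B <-> idle complex

**Our number.** The new charge of 20 mM stands closer to maple's 28 mM than to birch's 44 mM, so we take maple's rate. That gives 3.07 h as the clearing time, the charge of starting material divided by the rate of target. Percent of target is then the time over the clearing time, provided partner lasts, and after the protic impurity takes its share 30.0 mM of partner remains, more than the charge. We commit to 16.3 % for Sunday's and 65.1 % for Tuesday's.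

**The forecast.** Holding that “The target forms at a nearly constant rate in mM, not in percent”, the forecast names Tuesday's, with 18 % for Sunday's and 60 % for Tuesday's. That is above us on Sunday's and below us on Tuesday's.

**The flasks.** Sunday's gives 15.3 % and Tuesday's 57.6 %, so Tuesday's ends higher.

    partner + free catalyst → catalyst intermediate A (k = 183 M⁻¹ min⁻¹)
    starting material + catalyst intermediate A ⇌ catalyst intermediate B (K = 110 M⁻¹, k = 1350 M⁻¹ min⁻¹)
    catalyst intermediate B ⇌ by-product + catalyst intermediate C (K = 0.970 M, k = 9.31 min⁻¹)
    catalyst intermediate C → free catalyst + target (k = 2.04 min⁻¹)
    partner + protic impurity → quenched reagent (k = 2.89 M⁻¹ min⁻¹)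
    starting material → decomposition product (k = 2.30 × 10⁻⁵ min⁻¹)
    partner + catalyst intermediate B ⇌ idle complex, settled at all times (K = 30.0 M⁻¹)

**Still running.** Tuesday's stops at 2.0 h, short of the clearing time of 3.07 h, with 42 % of its starting material still there. A further flask like Tuesday's but with 5.0 mM of starting material clears in 46.3 min at maple's rate, sooner than 2.0 h, and it does reach 98.6 % target. Neither new flask is at rest: Sunday's left until 5.00 h reaches 99.5 %, and Tuesday's left until 20.0 h gains 42 points to reach 99.7 %, with 0.251 % as decomposition product.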